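**Plan**

- Numbering: flavanone numbering, unprimed for the 7‑hydroxy half (unit 1) and doubly primed for the 5,7‑dihydroxy half (unit 2). The enabling feature is that the C3–C3'' bond joining the two rings C sits inside the carbon row C4–C3–C3''–C4''. As a 1,3‑diene (C4=C3–C3''=C4'') this row is what an alkyne C3≡C3'' becomes when the benzylic carbons of two styrenes (future C4 and C4'') are delivered to it by metathesis.
- Cuts, in retrosynthetic order: the O‑protecting groups; the C4/C4'' carbonyl oxygens (back to a 3,3''‑bi(2H‑chromene)); the ring bonds C3–C4 and C3''–C4'' (ene–yne–ene ring‑closing metathesis); the aryl ether bonds O1–C2 and O1''–C2''; the bonds C2–C3 and C3''–C2'' (two aldehyde alkynylations).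
- Forward: the chain is joined linearly (aldehyde 2 + silylacetylene, first aryl ether, desilylation, aldehyde 2 again, second aryl ether). Both rings C then close in one operation, and C4/C4'' are oxygenated afterwards.
- Stereochemistry: C2 and C2'' come from two catalyst‑controlled alkynylations, each inverted once in a Mitsunobu etherification. C3 and C3'' are set last by equilibration next to the ketones to the 2,3‑trans and 2'',3''‑trans arrangement.
- Protection: ring‑A phenols as benzyl ethers; the two 4'‑type phenols as benzyl carbonates, which are acceptors (the C2–O substitutions stay SN2) and leave in the same final hydrogenolysis.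

Key step: step 10

Assumption: the (R,R)‑ProPhenol–zinc catalyst is taken to deliver the alkynyl group to the aldehyde face that gives the (S)‑carbinols 5 and 11; should the sense on these aldehydes be the opposite, the (S,S)‑ligand is used in steps 2 and 6 and nothing else changes.

Remark: the descriptor at C2/C2'' alternates along the route only because the rank of the C3 substituent relative to the aryl group changes (silylalkynyl, ethynyl, alkenyl, alkyl); the only real inversions are steps 4 and 9.

**Route**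

Step 1
Reactants: 1 4-hydroxybenzaldehyde
Product: 2 benzyl 4-formylphenyl carbonate
Conditions: CbzCl (1.1 equiv), Et3N (1.2 equiv), CH2Cl2, 0 °C
Reagents that add atoms: benzyl chloroformate, O=C(Cl)OCc1ccccc1
Why: O‑acylation of the phenol with a chloroformate; the carbonate turns the para oxygen from a donor into an acceptor, so the later benzylic/propargylic C–O substitutions should not ionize, and it is hydrogenolysed at the end with the benzyl ethers.

Step 2
Reactants: 2 benzyl 4-formylphenyl carbonate; 3 trimethylsilylacetylene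
Product: 5 benzyl 4-[(1S)-1-hydroxy-3-(trimethylsilyl)prop-2-yn-1-yl]phenyl carbonate, via methyl(trimethylsilylethynyl)zinc 4 (not isolated)
Conditions: 3 (3 equiv), Me2Zn (3 equiv), (R,R)-ProPhenol (10 mol %), Ph3P=O (20 mol %), toluene, 4 °C; aq NH4Cl
Reagents that add atoms: none
Why: zinc–ProPhenol catalytic asymmetric alkynylation of an aromatic aldehyde, in which the dinuclear zinc catalyst binds aldehyde and alkynyl side by side and transfers the alkynyl group to one carbonyl face, setting the future C2 as the (S)‑carbinol; the electron‑poor aldehyde is a good substrate and Me2Zn should leave the carbonate alone.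

Step 3
Reactants: 6 4-(benzyloxy)-2-hydroxybenzaldehyde
Product: 7 5-(benzyloxy)-2-ethenylphenol
Conditions: Ph3PCH3Br (2.5 equiv), KOtBu (2.5 equiv), THF, 0 °C to rt; aq NH4Cl
Reagents that add atoms: methyltriphenylphosphonium bromide, C[P+](c1ccccc1)(c1ccccc1)c1ccccc1.[Br-]
Why: Wittig methylenation of a salicylaldehyde with excess ylide (one equivalent of base is consumed by the phenol), the usual entry to 2‑vinylphenols; the product is used fresh.

Step 4
Reactants: 5 benzyl 4-[(1S)-1-hydroxy-3-(trimethylsilyl)prop-2-yn-1-yl]phenyl carbonate; 7 5-(benzyloxy)-2-ethenylphenol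
Product: 8 benzyl 4-[(1R)-1-[5-(benzyloxy)-2-ethenylphenoxy]-3-(trimethylsilyl)prop-2-yn-1-yl]phenyl carbonate
Conditions: PPh3 (1.5 equiv), DIAD (1.5 equiv), toluene, 0 °C to rt
Reagents that add atoms: none
Why: Mitsunobu etherification, in which the phenoxide displaces the alkoxyphosphonium group by SN2 with inversion ((S)‑carbinol to (R)‑ether, the spatial arrangement of C2 in the target); the alkynyl group and the acceptor‑substituted aryl ring should suppress ionization, and the non‑polar solvent keeps the ion pair tight.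

Step 5
Reactants: 8 benzyl 4-[(1R)-1-[5-(benzyloxy)-2-ethenylphenoxy]-3-(trimethylsilyl)prop-2-yn-1-yl]phenyl carbonate
Product: 9 benzyl 4-[(1S)-1-[5-(benzyloxy)-2-ethenylphenoxy]prop-2-yn-1-yl]phenyl carbonate
Conditions: AgNO3 (0.2 equiv), CH2Cl2/MeOH/H2O (7:4:1), rt, dark
Reagents that add atoms: none
Why: silver‑catalysed protodesilylation of the alkynylsilane through the silver acetylide under neutral conditions, chosen because K2CO3/MeOH would cleave the aryl carbonates; the stereocentre is untouched and its descriptor changes only because ethynyl ranks below aryl.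

Step 6
Reactants: 9 benzyl 4-[(1S)-1-[5-(benzyloxy)-2-ethenylphenoxy]prop-2-yn-1-yl]phenyl carbonate; 2 benzyl 4-formylphenyl carbonate
Product: 11 benzyl 4-[(1R,4S)-1-[5-(benzyloxy)-2-ethenylphenoxy]-4-(4-{[(benzyloxy)carbonyl]oxy}phenyl)-4-hydroxybut-2-yn-1-yl]phenyl carbonate, via methylzinc acetylide 10 (not isolated)
Conditions: 9 (1.0 equiv), Me2Zn (3 equiv), (R,R)-ProPhenol (20 mol %), Ph3P=O (40 mol %), toluene, 4 °C; then 2 (1.5 equiv); aq NH4Cl
Reagents that add atoms: none
Why: second zinc–ProPhenol alkynylation with alkyne 9 as the nucleophile; the existing centre lies four bonds away across the alkyne, so the catalyst alone should set the new carbinol (future C2'') as (S), and any leakage would appear as a separable diastereomer.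

Step 7
Reactants: 12 2,4,6-trihydroxybenzaldehyde
Product: 13 2,4-bis(benzyloxy)-6-hydroxybenzaldehyde
Conditions: BnBr (2.05 equiv), K2CO3 (2.2 equiv), DMF, 0 °C to rt
Reagents that add atoms: benzyl bromide, BrCc1ccccc1
Why: Williamson benzylation; the hydroxyl hydrogen‑bonded to the formyl group is the least nucleophilic site and should stay free when two equivalents of halide are used, as is known for acylphloroglucinols.

Step 8
Reactants: 13 2,4-bis(benzyloxy)-6-hydroxybenzaldehyde
Product: 14 3,5-bis(benzyloxy)-2-ethenylphenol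
Conditions: Ph3PCH3Br (3 equiv), KOtBu (3 equiv), THF, 0 to 40 °C; aq NH4Cl
Reagents that add atoms: methyltriphenylphosphonium bromide, C[P+](c1ccccc1)(c1ccccc1)c1ccccc1.[Br-]
Why: Wittig methylenation as in step 3; the electron‑rich phenoxide aldehyde reacts more slowly, hence excess ylide and mild warming, and the acid‑sensitive product is used immediately.

Step 9
Reactants: 11 benzyl 4-[(1R,4S)-1-[5-(benzyloxy)-2-ethenylphenoxy]-4-(4-{[(benzyloxy)carbonyl]oxy}phenyl)-4-hydroxybut-2-yn-1-yl]phenyl carbonate; 14 3,5-bis(benzyloxy)-2-ethenylphenol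
Product: 15 (1R,4R)-1-[5-(benzyloxy)-2-ethenylphenoxy]-4-[3,5-bis(benzyloxy)-2-ethenylphenoxy]-1,4-bis(4-{[(benzyloxy)carbonyl]oxy}phenyl)but-2-yne
Conditions: PPh3 (2 equiv), DIAD (2 equiv), toluene, 0 °C to rt
Reagents that add atoms: none
Why: second Mitsunobu etherification with SN2 inversion ((S)‑carbinol to (R)‑ether, the spatial arrangement of C2'' in the target), relying on the same electronic bias against ionization as step 4.

Step 10
Reactants: 15 (1R,4R)-1-[5-(benzyloxy)-2-ethenylphenoxy]-4-[3,5-bis(benzyloxy)-2-ethenylphenoxy]-1,4-bis(4-{[(benzyloxy)carbonyl]oxy}phenyl)but-2-yne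
Product: 16 (2R,2''R)-7,5'',7''-tris(benzyloxy)-2,2''-bis(4-{[(benzyloxy)carbonyl]oxy}phenyl)-2H,2''H-3,3''-bichromene
Conditions: second-generation Grubbs catalyst RuCl2(=CHPh)(H2IMes)(PCy3) (10 mol %), degassed CH2Cl2 (0.005 M), 40 °C, slow argon stream, dark
Reagents that add atoms: none
Why: The catalyst enters at either terminal styrene to give a 2‑alkoxybenzylidene ruthenium species whose carbene carbon (C4) adds to the near alkyne carbon (C3); opening of the ruthenacyclobutene closes ring C of unit 1 as C3=C4 and leaves a vinylcarbene on C3''. This carbene then undergoes ring‑closing metathesis with the second styrene, forming C3''=C4'', closing ring C of unit 2 and passing the metal on as a methylidene, so that ethene is the only by‑product; entry at the other styrene runs the same sequence in reverse and gives the same diene. The closest known reaction type is the tandem dienyne (ene–yne–ene) ring‑closing metathesis of 1,4‑bis(alkenyloxy)but‑2‑ynes to 3,3'‑linked bis(oxacycloalkene) dienes. Ring C of unit 1 closes in the exo mode of enyne metathesis (six‑membered, only C3 of the alkyne in the ring) and ring C of unit 2 by carbene–alkene ring closure (six‑membered). No stereocentre is formed; C2 and C2'' are only carried through, which the neutral, non‑Lewis‑acidic catalyst and the acceptor‑substituted 2‑aryl groups should permit. The selectivity needed is exo over endo addition to the alkyne, secured by the four‑atom spacer C4a–C8a–O1–C2 between carbene carbon and alkyne (endo addition would demand a seven‑membered ring holding both alkyne carbons), together with cyclization over oligomerization, secured by high dilution.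

Step 11
Reactants: 16 (2R,2''R)-7,5'',7''-tris(benzyloxy)-2,2''-bis(4-{[(benzyloxy)carbonyl]oxy}phenyl)-2H,2''H-3,3''-bichromene
Product: 18 (2S,2''S)-7,5'',7''-tris(benzyloxy)-2,2''-bis(4-{[(benzyloxy)carbonyl]oxy}phenyl)-3,3''-bichromane-4,4''-diol (mixture of C3/C4/C3''/C4'' diastereomers), via 4,4''-bis(dihydroboryl) adduct 17 (not isolated)
Conditions: BH3·SMe2 (4 equiv), THF, 0 °C to rt; MeOH; then 30% H2O2, aq NaHCO3 (pH about 8), 0 °C to rt
Reagents that add atoms: hydrogen peroxide, OO; borane–dimethyl sulfide, [BH3-][S+](C)C (its boron is found only in intermediate 17)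
Why: hydroboration–oxidation, in which boron should go to the less substituted diene termini C4 and C4'' (as with 2,3‑dialkylbutadienes and β,β‑disubstituted styrenes) and hydrogen syn to C3 and C3'' from the face opposite the 2‑aryl groups, oxidation then giving the 4,4''‑diol with retention; the new C3/C4 configurations are not carried into the target, and buffered peroxide attacks boron much faster than the carbonates.

Step 12
Reactants: 18 (2S,2''S)-7,5'',7''-tris(benzyloxy)-2,2''-bis(4-{[(benzyloxy)carbonyl]oxy}phenyl)-3,3''-bichromane-4,4''-diol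
Product: 20 (2S,3R,2''S,3''R)-7,5'',7''-tris(benzyloxy)-2,2''-bis(4-{[(benzyloxy)carbonyl]oxy}phenyl)-3,3''-bichromane-4,4''-dione, via cis-rich diketone 19 (not isolated)
Conditions: DMP (3 equiv), CH2Cl2, 0 °C to rt; aq Na2S2O3/NaHCO3 wash; crude in CH2Cl2, DBU (0.2 equiv), 0 °C to rt
Reagents that add atoms: none
Why: Dess–Martin oxidation of the two benzylic alcohols followed by base‑mediated epimerization through the enolates at C3 and C3'', which should bring each 3‑substituent trans (diequatorial) to its 2‑aryl group as in other 3‑substituted flavanones; with C2 and C2'' fixed this single thermodynamic isomer is (2S,3R,2''S,3''R), and catalytic amidine in an aprotic solvent for a short time is chosen to avoid opening of the pyranone rings.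

Step 13
Reactants: 20 (2S,3R,2''S,3''R)-7,5'',7''-tris(benzyloxy)-2,2''-bis(4-{[(benzyloxy)carbonyl]oxy}phenyl)-3,3''-bichromane-4,4''-dione
Product: 21 (2S,3R,2''S,3''R)-7,5'',7''-trihydroxy-2,2''-bis(4-hydroxyphenyl)-3,3''-bichromane-4,4''-dione (CNP0138443.1)
Conditions: H2 (1 atm), 10% Pd/C, EtOAc/MeOH, rt
Reagents that add atoms: none
Why: hydrogenolysis of three aryl benzyl ethers and two aryl benzyl carbonates (the latter losing CO2) under neutral conditions that neither enolize nor open the flavanone rings; the reaction is stopped at full debenzylation to spare the benzylic C2–O bonds.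

**Compound list**

1 | 4-hydroxybenzaldehyde | O=Cc1ccc(O)cc1 | starting material
2 | benzyl 4-formylphenyl carbonate | O=Cc1ccc(OC(=O)OCc2ccccc2)cc1 | intermediate
3 | trimethylsilylacetylene | C#C[Si](C)(C)C | starting material
4 | methyl[(trimethylsilyl)ethynyl]zinc | C[Zn]C#C[Si](C)(C)C | intermediate (not isolated)
5 | benzyl 4-[(1S)-1-hydroxy-3-(trimethylsilyl)prop-2-yn-1-yl]phenyl carbonate | O[C@H](C#C[Si](C)(C)C)c1ccc(OC(=O)OCc2ccccc2)cc1 | intermediate
6 | 4-(benzyloxy)-2-hydroxybenzaldehyde | O=Cc1ccc(OCc2ccccc2)cc1O | starting material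
7 | 5-(benzyloxy)-2-ethenylphenol | C=Cc1ccc(OCc2ccccc2)cc1O | intermediate
8 | benzyl 4-[(1R)-1-[5-(benzyloxy)-2-ethenylphenoxy]-3-(trimethylsilyl)prop-2-yn-1-yl]phenyl carbonate | C=Cc1ccc(OCc2ccccc2)cc1O[C@H](c1ccc(OC(=O)OCc2ccccc2)cc1)C#C[Si](C)(C)C | intermediate
9 | benzyl 4-[(1S)-1-[5-(benzyloxy)-2-ethenylphenoxy]prop-2-yn-1-yl]phenyl carbonate (same spatial arrangement as 8) | C=Cc1ccc(OCc2ccccc2)cc1O[C@H](c1ccc(OC(=O)OCc2ccccc2)cc1)C#C | intermediate
10 | methylzinc acetylide of 9 (zinc on the alkyne terminus) | C=Cc1ccc(OCc2ccccc2)cc1O[C@H](c1ccc(OC(=O)OCc2ccccc2)cc1)C#C[Zn]C | intermediate (not isolated)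
11 | benzyl 4-[(1R,4S)-1-[5-(benzyloxy)-2-ethenylphenoxy]-4-(4-{[(benzyloxy)carbonyl]oxy}phenyl)-4-hydroxybut-2-yn-1-yl]phenyl carbonate | C=Cc1ccc(OCc2ccccc2)cc1O[C@H](c1ccc(OC(=O)OCc2ccccc2)cc1)C#C[C@@H](O)c1ccc(OC(=O)OCc2ccccc2)cc1 | intermediate
12 | 2,4,6-trihydroxybenzaldehyde | O=Cc1c(O)cc(O)cc1O | starting material
13 | 2,4-bis(benzyloxy)-6-hydroxybenzaldehyde | O=Cc1c(O)cc(OCc2ccccc2)cc1OCc1ccccc1 | intermediate
14 | 3,5-bis(benzyloxy)-2-ethenylphenol | C=Cc1c(O)cc(OCc2ccccc2)cc1OCc1ccccc1 | intermediate
15 | (1R,4R)-1-[5-(benzyloxy)-2-ethenylphenoxy]-4-[3,5-bis(benzyloxy)-2-ethenylphenoxy]-1,4-bis(4-{[(benzyloxy)carbonyl]oxy}phenyl)but-2-yne | C=Cc1ccc(OCc2ccccc2)cc1O[C@H](c1ccc(OC(=O)OCc2ccccc2)cc1)C#C[C@H](Oc1cc(OCc2ccccc2)cc(OCc2ccccc2)c1C=C)c1ccc(OC(=O)OCc2ccccc2)cc1 | intermediate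
16 | (2R,2''R)-7,5'',7''-tris(benzyloxy)-2,2''-bis(4-{[(benzyloxy)carbonyl]oxy}phenyl)-2H,2''H-3,3''-bichromene | O=C(OCc1ccccc1)Oc1ccc(cc1)[C@H]1Oc2cc(OCc3ccccc3)ccc2C=C1C1=Cc2c(OCc3ccccc3)cc(OCc3ccccc3)cc2O[C@@H]1c1ccc(OC(=O)OCc2ccccc2)cc1 | intermediate
17 | 4,4''-bis(dihydroboryl) adduct of 16 (boron on C4 and C4'', hydrogen on C3 and C3''; C3/C4 configurations not assigned) | BC1c2ccc(OCc3ccccc3)cc2O[C@H](c2ccc(OC(=O)OCc3ccccc3)cc2)C1C1C(B)c2c(OCc3ccccc3)cc(OCc3ccccc3)cc2O[C@@H]1c1ccc(OC(=O)OCc2ccccc2)cc1 | intermediate (not isolated)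
18 | (2S,2''S)-7,5'',7''-tris(benzyloxy)-2,2''-bis(4-{[(benzyloxy)carbonyl]oxy}phenyl)-3,3''-bichromane-4,4''-diol, diastereomer mixture at C3/C4/C3''/C4'' (expected mainly 2,3-cis, 3,4-trans in each half) | OC1c2ccc(OCc3ccccc3)cc2O[C@H](c2ccc(OC(=O)OCc3ccccc3)cc2)C1C1C(O)c2c(OCc3ccccc3)cc(OCc3ccccc3)cc2O[C@@H]1c1ccc(OC(=O)OCc2ccccc2)cc1 | intermediate
19 | (2S,2''S)-7,5'',7''-tris(benzyloxy)-2,2''-bis(4-{[(benzyloxy)carbonyl]oxy}phenyl)-3,3''-bichromane-4,4''-dione, C3/C3'' epimer mixture (kinetically mostly 2,3-cis) | O=C1c2ccc(OCc3ccccc3)cc2O[C@H](c2ccc(OC(=O)OCc3ccccc3)cc2)C1C1C(=O)c2c(OCc3ccccc3)cc(OCc3ccccc3)cc2O[C@@H]1c1ccc(OC(=O)OCc2ccccc2)cc1 | intermediate (not isolated)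
20 | (2S,3R,2''S,3''R)-7,5'',7''-tris(benzyloxy)-2,2''-bis(4-{[(benzyloxy)carbonyl]oxy}phenyl)-3,3''-bichromane-4,4''-dione (2,3-trans and 2'',3''-trans) | O=C1c2ccc(OCc3ccccc3)cc2O[C@H](c2ccc(OC(=O)OCc3ccccc3)cc2)[C@H]1[C@H]1C(=O)c2c(OCc3ccccc3)cc(OCc3ccccc3)cc2O[C@@H]1c1ccc(OC(=O)OCc2ccccc2)cc1 | intermediate
21 | (2S,3R,2''S,3''R)-7,5'',7''-trihydroxy-2,2''-bis(4-hydroxyphenyl)-3,3''-bichromane-4,4''-dione (CNP0138443.1) | O=C1c2ccc(O)cc2O[C@H](c2ccc(O)cc2)[C@H]1[C@H]1C(=O)c2c(O)cc(O)cc2O[C@@H]1c1ccc(O)cc1 | target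

**Count and risks**

Total: 13 steps. Longest linear sequence: 10 steps (1, 2, 4, 5, 6, 9, 10, 11, 12, 13); steps 3 and 7–8 are side branches.

Most likely to fail:

1. Step 10. The relay may stall: the first‑formed 2‑alkoxybenzylidene can rest as an oxygen‑chelated carbene, and the alkyne, flanked by two branched carbons, may not enter the coordination sphere. Ring closure would then stop after one ring, or be overtaken by intermolecular metathesis and catalyst decay; forcing it by heat risks thermal opening of the 2H‑chromene and loss of configuration at C2/C2''. Fallback, setting out from 15 and returning at 16: the alkyne is first converted by cross‑metathesis with ethene (same ruthenium catalyst, ethene 2–3 atm, toluene, 70 °C) into the 2,3‑dimethylidene tetraene F1, since the small methylidene carbene can reach the alkyne where a tethered benzylidene may not. F1 is then closed twice by ordinary diene ring‑closing metathesis, each styrene with its neighbouring 1,1‑disubstituted alkene (CH2Cl2, 40 °C, argon), to give 16.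

2. Step 11. Boron delivery may be misdirected: the electron‑rich ring‑A aryl groups favour boron at C3/C3'' while sterics favour C4/C4'', so loss of regiocontrol would place oxygen on C3. Fallback, setting out from 16 and returning at 19: both alkenes are dihydroxylated (K2OsO4·2H2O cat., NMO, acetone/H2O), which puts oxygen on C4 and C4'' regardless of polarization, giving the 3,4,3'',4''‑tetraol F2. IBX (DMSO, rt) oxidizes the two secondary benzylic hydroxyls without glycol cleavage to the bis(3‑hydroxy‑4‑ketone) F3. SmI2 (THF/MeOH, −78 °C) then removes both α‑hydroxyls, and would also reduce any ene‑dione formed by β‑elimination, to give diketone 19 as an epimer mixture, which is equilibrated with DBU as in step 12.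

3. Step 9. Capture of the alkoxyphosphonium ion at the congested C2'' carbinol by the weakly acidic, acid‑sensitive vinylphenol 14 may be slow, so that ionization (erosion of configuration), alkylation of the reduced azodicarboxylate or oligomerization of 14 takes over. Fallback, setting out from 11 and returning at 15: the Mitsunobu reaction is run instead with the more acidic and stable aldehyde 13 (PPh3, DIAD, toluene, 0 °C) to give the formyl ether F4. Its aldehyde is then methylenated under non‑basic Takai–Lombardo conditions (Zn, CH2Br2, TiCl4, THF/CH2Cl2, 0 °C), which should spare the carbonates, the alkyne and the styrene, to give 15.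

Further compounds
F1 | step 10 | (1R,4R)-1-[5-(benzyloxy)-2-ethenylphenoxy]-4-[3,5-bis(benzyloxy)-2-ethenylphenoxy]-1,4-bis(4-{[(benzyloxy)carbonyl]oxy}phenyl)-2,3-dimethylidenebutane | C=Cc1ccc(OCc2ccccc2)cc1O[C@H](c1ccc(OC(=O)OCc2ccccc2)cc1)C(=C)C(=C)[C@H](Oc1cc(OCc2ccccc2)cc(OCc2ccccc2)c1C=C)c1ccc(OC(=O)OCc2ccccc2)cc1
F2 | step 11 | (2R,2''R)-7,5'',7''-tris(benzyloxy)-2,2''-bis(4-{[(benzyloxy)carbonyl]oxy}phenyl)-3,3''-bichromane-3,4,3'',4''-tetraol (C3/C4 diastereomer mixture) | OC1c2ccc(OCc3ccccc3)cc2O[C@H](c2ccc(OC(=O)OCc3ccccc3)cc2)C1(O)C1(O)C(O)c2c(OCc3ccccc3)cc(OCc3ccccc3)cc2O[C@@H]1c1ccc(OC(=O)OCc2ccccc2)cc1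
F3 | step 11 | (2R,2''R)-7,5'',7''-tris(benzyloxy)-2,2''-bis(4-{[(benzyloxy)carbonyl]oxy}phenyl)-3,3''-dihydroxy-3,3''-bichromane-4,4''-dione (C3/C3'' diastereomer mixture) | O=C1c2ccc(OCc3ccccc3)cc2O[C@H](c2ccc(OC(=O)OCc3ccccc3)cc2)C1(O)C1(O)C(=O)c2c(OCc3ccccc3)cc(OCc3ccccc3)cc2O[C@@H]1c1ccc(OC(=O)OCc2ccccc2)cc1
F4 | step 9 | (1R,4R)-1-[5-(benzyloxy)-2-ethenylphenoxy]-4-[3,5-bis(benzyloxy)-2-formylphenoxy]-1,4-bis(4-{[(benzyloxy)carbonyl]oxy}phenyl)but-2-yne | C=Cc1ccc(OCc2ccccc2)cc1O[C@H](c1ccc(OC(=O)OCc2ccccc2)cc1)C#C[C@H](Oc1cc(OCc2ccccc2)cc(OCc2ccccc2)c1C=O)c1ccc(OC(=O)OCc2ccccc2)cc1
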